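The chroman is cut at C4–C4a (and at C2–C1′). The C2–C3–C4 unit with its isopropyl and isobutyl groups is the commercial self-aldol dimer of isovaleraldehyde. It is hung on O1 of a phloroglucinol ether as an α-acetoxy aryl acetal. A confined chiral acid ionises this to a 1-aryloxyallyl cation. Its terminus C4 is attacked by A-ring carbon C4a, which the C5 and C7 oxygens, ortho and para to it, make nucleophilic. The resulting 4H-chromene is protonated at C3 and arylated at C2 in the same flask. One operation thus closes the pyran ring, forms two C–C bonds and sets C4, C3 and C2 by relay. Fourfold formylation and demethylation finish the synthesis.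

Key step: step 4

Assumption: chroman numbering (O1, C2, C3, C4, C4a, C5–C8, C8a; B′ ring C1′–C6′) is used for all compounds. Which antipode of the chiral acid leads to the (4S) series has to be found by experiment; both antipodes are accessible.

Step 1
Reactants: 1 (E)-2-isopropyl-5-methylhex-2-enal
Product: 2 (E)-2-isopropyl-5-methylhex-2-enoic acid
Conditions: NaClO2, NaH2PO4, 2-methyl-2-butene, t-BuOH/H2O, 0 °C to rt
Reagents that add atoms: sodium chlorite, [Na+].[O-]Cl=O
Why: Pinnick oxidation takes the enal to the acid without touching or isomerising the trisubstituted E alkene, because the scavenger removes the hypochlorous acid, and no stereocenter is formed.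

Step 2
Reactants: 2 (E)-2-isopropyl-5-methylhex-2-enoic acid; 3 3,5-dimethoxyphenol
Product: 4 3,5-dimethoxyphenyl (E)-2-isopropyl-5-methylhex-2-enoate
Conditions: DCC, DMAP (cat.), CH2Cl2, 0 °C to rt
Reagents that add atoms: none
Why: Steglich esterification forms the O1–C2 bond at the robust ester level, where DMAP-mediated acyl transfer goes to the phenol oxygen and not to the electron-rich ring carbons, and no stereocenter is formed.

Step 3
Reactants: 4 3,5-dimethoxyphenyl (E)-2-isopropyl-5-methylhex-2-enoate
Product: 6 (E)-1-(3,5-dimethoxyphenoxy)-2-isopropyl-5-methylhex-2-en-1-yl acetate (racemic at the acetal carbon C2), via aluminium hemiacetal 5 (not isolated)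
Conditions: DIBAL-H, CH2Cl2, −78 °C; then pyridine, DMAP, Ac2O, −78 to 0 °C
Reagents that add atoms: acetic anhydride, CC(=O)OC(C)=O
Why: Reductive acetylation of an ester: DIBAL-H adds once to the ester carbonyl, the tetrahedral aluminium hemiacetal 5 persists at −78 °C and is acylated in situ, so C2 reaches the aldehyde level with O1 still attached, and the new racemic acetal center is erased in step 4.

Step 4
Reactants: 6 (E)-1-(3,5-dimethoxyphenoxy)-2-isopropyl-5-methylhex-2-en-1-yl acetate; 7 1,3,5-trimethoxybenzene
Product: 11 (2R,3R,4S)-4-isobutyl-3-isopropyl-5,7-dimethoxy-2-(2,4,6-trimethoxyphenyl)chroman, via aryloxyallyl cation 8 (not isolated), via 4H-chromene 9 (not isolated), via cyclic oxocarbenium ion 10 (not isolated)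
Conditions: chiral imidodiphosphorimidate (IDPi) Brønsted acid (5 mol %), toluene (0.01 M), −60 °C; then 7 (3 equiv), −60 to −20 °C
Reagents that add atoms: none
Why: Proposed new method: the confined chiral acid ionises 6 in one sense only, since acetate is the better leaving group and the aryloxy-stabilised allyl cation 8 the better cation, and holds 8 as a contact ion pair. The U-shaped conformer of 8 closes the pyran ring by attack of A-ring carbon C4a, which is ortho to C5-OMe and para to C7-OMe, on the allyl terminus C4 (6-endo-trig Friedel–Crafts closure, equally a cationic oxa-6π electrocyclisation), and proton loss gives 9; the closest known reaction types are the Lewis-acid formal [4+2] of aryl oxocarbenium ions with alkenes (oxa-Povarov reaction), which ends in the same arene-to-cation closure, the chiral-acid ionic Diels–Alder reaction of vinyl oxocarbenium ion pairs made from enal acetals, and the chiral-acid asymmetric Nazarov cyclisation. C4 is set by the chiral anion, which selects one of the two helical folds of the achiral cation, while the E alkene of 6 places the isobutyl group outside and H inside. C3 is set by protonation of the enol ether of 9 anti to the isobutyl group, which A(1,2) strain with the isopropyl group and peri strain with C5-OMe hold pseudoaxial, so that the two alkyl groups end up cis in 10. C2 is set when 7 attacks 10 from the face opposite both alkyl groups, which gives the 2,3-trans-2,4-trans product; this should also be the more stable one, because C2 can equilibrate through reversible C2–O1 ionisation. The step needs cyclisation to outrun intermolecular arylation and attack at C2, which the O1 tether (attack at C2 would need a four-membered ring), high dilution and the late addition of 7 secure.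

Step 5
Reactants: 11 (2R,3R,4S)-4-isobutyl-3-isopropyl-5,7-dimethoxy-2-(2,4,6-trimethoxyphenyl)chroman
Product: 12 (2R,3R,4S)-2-(3,5-diformyl-2,4,6-trimethoxyphenyl)-4-isobutyl-3-isopropyl-5,7-dimethoxychroman-6,8-dicarbaldehyde
Conditions: Cl2CHOMe (excess), TiCl4 (excess), CH2Cl2, −78 to 0 °C; then ice/aq HCl
Reagents that add atoms: dichloromethyl methyl ether, COC(Cl)Cl; water, O
Why: Rieche formylation: each of the four free ring positions (C6, C8, C3′, C5′) lies between two oxygen substituents, exhaustive substitution leaves no regiochemical choice, twofold formylation of phloroglucinol ethers is standard under these conditions, and C3 and C4 are not involved, while C2, should it ionise, returns to the favoured 2,3-trans form.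

Step 6
Reactants: 12 (2R,3R,4S)-2-(3,5-diformyl-2,4,6-trimethoxyphenyl)-4-isobutyl-3-isopropyl-5,7-dimethoxychroman-6,8-dicarbaldehyde
Product: 13 sideroxylonal A
Conditions: BCl3 (excess), CH2Cl2, −78 °C to rt; then H2O
Reagents that add atoms: none
Why: Chelation-assisted ether cleavage: each of the five methoxy groups is ortho to a formyl group and is cleaved by BCl3 through a six-membered boron chelate with chloride attack on the methyl group, while the two complexed formyl groups on ring B′ disfavour ionisation of the hindered C2–O1 bond, so no stereocenter is touched.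

Compound list
1 | (E)-2-isopropyl-5-methylhex-2-enal (self-aldol condensation dimer of isovaleraldehyde, commercial flavour chemical) | CC(C)C/C=C(C(C)C)/C=O | starting material
2 | (E)-2-isopropyl-5-methylhex-2-enoic acid | CC(C)C/C=C(C(C)C)/C(=O)O | intermediate
3 | 3,5-dimethoxyphenol | COc1cc(O)cc(OC)c1 | starting material
4 | 3,5-dimethoxyphenyl (E)-2-isopropyl-5-methylhex-2-enoate | CC(C)C/C=C(C(C)C)/C(=O)Oc1cc(OC)cc(OC)c1 | intermediate
5 | diisobutylaluminium alkoxide of the aryl hemiacetal formed from 4 (not isolated) | CC(C)C/C=C(C(C)C)/C(O[Al](CC(C)C)CC(C)C)Oc1cc(OC)cc(OC)c1 | intermediate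
6 | (E)-1-(3,5-dimethoxyphenoxy)-2-isopropyl-5-methylhex-2-en-1-yl acetate, racemic at the acetal carbon | CC(C)C/C=C(C(C)C)/C(OC(C)=O)Oc1cc(OC)cc(OC)c1 | intermediate
7 | 1,3,5-trimethoxybenzene | COc1cc(OC)cc(OC)c1 | starting material
8 | (E)-1-(3,5-dimethoxyphenoxy)-2-isopropyl-5-methylhex-2-en-1-ylium, the 1-aryloxyallyl cation paired with the chiral anion (not isolated) | CC(C)C/C=C(C(C)C)/C=[O+]c1cc(OC)cc(OC)c1 | intermediate
9 | (4S)-4-isobutyl-3-isopropyl-5,7-dimethoxy-4H-chromene (not isolated) | CC(C)C[C@@H]1c2c(OC)cc(OC)cc2OC=C1C(C)C | intermediate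
10 | (3R,4S)-4-isobutyl-3-isopropyl-5,7-dimethoxy-3,4-dihydrochromenylium, isopropyl and isobutyl cis (not isolated) | CC(C)C[C@@H]1c2c(OC)cc(OC)cc2[O+]=C[C@@H]1C(C)C | intermediate
11 | (2R,3R,4S)-4-isobutyl-3-isopropyl-5,7-dimethoxy-2-(2,4,6-trimethoxyphenyl)chroman (2,3-trans, 3,4-cis) | CC(C)C[C@@H]1c2c(OC)cc(OC)cc2O[C@@H](c2c(OC)cc(OC)cc2OC)[C@@H]1C(C)C | intermediate
12 | (2R,3R,4S)-2-(3,5-diformyl-2,4,6-trimethoxyphenyl)-4-isobutyl-3-isopropyl-5,7-dimethoxychroman-6,8-dicarbaldehyde | CC(C)C[C@@H]1c2c(OC)c(C=O)c(OC)c(C=O)c2O[C@@H](c2c(OC)c(C=O)c(OC)c(C=O)c2OC)[C@@H]1C(C)C | intermediate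
13 | sideroxylonal A, (2R,3R,4S)-2-(3,5-diformyl-2,4,6-trihydroxyphenyl)-5,7-dihydroxy-4-isobutyl-3-isopropylchroman-6,8-dicarbaldehyde | CC(C)C[C@@H]1c2c(O)c(C=O)c(O)c(C=O)c2O[C@@H](c2c(O)c(C=O)c(O)c(C=O)c2O)[C@@H]1C(C)C | target

Total step count: 6. Longest linear sequence: 6 steps (1 to 13).

Steps most likely to fail

Step 4. Facial discrimination within the ion pair may be weak. The cation may also fold too slowly into the U shape, so that proton loss to the dienyl ether and intermolecular arylation take over. The fallback uses known chemistry, sets out from 4 and comes back at 11.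
- Methanesulfonic acid should turn 4 into racemic cis-4-isobutyl-3-isopropyl-5,7-dimethoxychroman-2-one F1. This is the known acid-mediated intramolecular hydroarylation of aryl enoates (hydrocoumarin synthesis), the same C4–C4a closure at the ester level.
- DIBAL-H at −78 °C should give the racemic lactol 4-isobutyl-3-isopropyl-5,7-dimethoxychroman-2-ol F2.
- Acetalisation with (−)-menthol under PPTS gives diastereomeric acetals. The (3R,4S)-2-menthyloxychroman F3 (either C2 anomer) is separated from them by chromatography or crystallisation, a classical resolution of a lactol.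
- BF3·OEt2 and 7 then exchange the menthyloxy group for the aryl group through ion 10 and give 11.
- Any C3 epimer should converge at this stage through 9 and 10, as in the main route.

Step 3. The aluminium hemiacetal may collapse with loss of the aryloxide before it is acylated. The fallback sets out from 1 and 3 and comes back at 11.
- Trimethyl orthoformate and catalytic p-TsOH should give the enal dimethyl acetal F4.
- TESOTf and 2,4,6-collidine convert it into the α-methoxy collidinium triflate F5.
- Under these basic conditions the oxygen of 3 attacks F5 to give the mixed methyl aryl acetal F6.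
- F6 takes the place of 6 in step 4, with methanol as the leaving group.
- A mixed alkyl aryl acetal can also ionise with loss of the phenol, so this precursor is second choice.

Step 5. The Lewis acid may open the C2–O1 bond, followed by proton loss from C3. The trimethoxyphenyl ring may be lost after ipso-protonation. The reaction may also stall before the fourth formyl group is in place. The fallback reverses the order of the endgame, sets out from 11 and comes back at 13.
- BBr3 in CH2Cl2 should give the pentaphenol (2R,3R,4S)-4-isobutyl-3-isopropyl-2-(2,4,6-trihydroxyphenyl)chroman-5,7-diol F7.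
- Vilsmeier–Haack formylation (POCl3, DMF; aqueous hydrolysis) is the standard twofold formylation of free phloroglucinol rings. It should then formylate both rings twice and give 13 directly, bypassing 12.

Further compounds
F1 | step 4 | racemic cis-4-isobutyl-3-isopropyl-5,7-dimethoxychroman-2-one (the (3R,4S) enantiomer is drawn) | CC(C)C[C@@H]1c2c(OC)cc(OC)cc2OC(=O)[C@@H]1C(C)C
F2 | step 4 | racemic cis-4-isobutyl-3-isopropyl-5,7-dimethoxychroman-2-ol, anomeric mixture (the (3R,4S) enantiomer is drawn) | CC(C)C[C@@H]1c2c(OC)cc(OC)cc2OC(O)[C@@H]1C(C)C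
F3 | step 4 | (3R,4S)-4-isobutyl-3-isopropyl-5,7-dimethoxy-2-[(1R,2S,5R)-menthyloxy]chroman, either C2 anomer | CC(C)C[C@@H]1c2c(OC)cc(OC)cc2OC(O[C@@H]2C[C@H](C)CC[C@H]2C(C)C)[C@@H]1C(C)C
F4 | step 3 | (E)-1,1-dimethoxy-2-isopropyl-5-methylhex-2-ene | CC(C)C/C=C(C(C)C)/C(OC)OC
F5 | step 3 | 1-[(E)-1-methoxy-2-isopropyl-5-methylhex-2-en-1-yl]-2,4,6-trimethylpyridinium triflate | CC(C)C/C=C(C(C)C)/C(OC)[n+]1c(C)cc(C)cc1C.[O-]S(=O)(=O)C(F)(F)F
F6 | step 3 | 1-{[(E)-1-methoxy-2-isopropyl-5-methylhex-2-en-1-yl]oxy}-3,5-dimethoxybenzene, racemic | CC(C)C/C=C(C(C)C)/C(OC)Oc1cc(OC)cc(OC)c1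
F7 | step 5 | (2R,3R,4S)-4-isobutyl-3-isopropyl-2-(2,4,6-trihydroxyphenyl)chroman-5,7-diol | CC(C)C[C@@H]1c2c(O)cc(O)cc2O[C@@H](c2c(O)cc(O)cc2O)[C@@H]1C(C)C
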